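**Plan**
1. Numbering (germacrane): ten-membered ring C1–C10 with C1=C10 (methyl C14 on C10) and C4=C5 (methyl C15 on C4), hydroxyls on C2 and C9, acyloxy on C6, lactone C12(=O)–O–C8 closed through C11(=C13H2) on C7.
2. Cuts: first the lactone C12–O8 bond and the C6 ester. The feature then used is the homoallylic alcohol O–C6–C7–C11=C13 on the ten-membered ring (a ring carbinol next to a ring carbon bearing a 1,1-disubstituted alkenyl branch), the retron of a [2,3]-Wittig shift. Cutting C6–C7 and reconnecting O6 to C13 opens the carbocycle to a 13-membered diallylic ether.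
3. The ether is cut at O–C13 (Williamson) and the chain at C9–C10 (alkenylmetal plus α-alkoxy aldehyde), leaving a C1–C6 alkenyl iodide (fragment A) and a C7–C9/C11–C13 aldehyde (fragment B).
4. Forward: fragments A and B are joined at C9–C10, the 13-membered ether ring is closed and contracted to the ten-membered carbocycle, the C6 ester is attached, and the five-membered lactone ring is formed last.
5. Stereocentres: C8 from (R)-solketal, C2 from a Brown methallylboration, C9 by chelation-controlled addition next to C8, C6 and C7 in the ring contraction, the side-chain centre from (R)-2-methylbutanoic acid.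
6. Alkene geometry: C1=C10 from a trans-hydroalumination/iodination, C4=C5 from a six-membered lactone, C7=C11 from an E-selective Horner–Wadsworth–Emmons reaction.

Key step: step 22

Remark: germacrane numbering is kept for all intermediates; where a CIP descriptor changes only because a protecting group alters the priorities, the SMILES is decisive.

**Fragment A (steps 1–7)**

Step 1
Reactants: 1 but-2-yn-1-ol
Product: 3 (2Z)-3-iodobut-2-en-1-ol, via cyclic alkenylaluminate 2 (not isolated)
Conditions: NaAlH2(OCH2CH2OMe)2, THF, 0 °C → rt; then I2, −78 → 0 °C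
Reagents that add atoms: iodine, II
Why: Hydroxyl-directed trans-hydroalumination of the propargylic alcohol puts aluminium on the distal alkyne carbon inside a five-membered aluminate, and iodinolysis with retention should give the Z iodide that becomes the C1=C10 alkene.

Step 2
Reactants: 3 (2Z)-3-iodobut-2-en-1-ol
Product: 4 (2Z)-3-iodobut-2-enal
Conditions: MnO2, CH2Cl2, rt (solution used directly)
Reagents that add atoms: none
Why: Allylic oxidation with MnO2 is neutral and chemoselective, so the Z geometry and the C–I bond should survive.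

Step 3
Reactants: 4 (2Z)-3-iodobut-2-enal
Product: 6 (2Z,4S)-2-iodo-6-methylhepta-2,6-dien-4-ol, via diisopinocampheylborinate ester 5 (not isolated)
Conditions: (−)-Ipc2BOMe, CH2=C(CH3)CH2MgCl, Et2O, −78 °C → rt; then 4, −78 °C; then NaOH, H2O2, 0 °C → rt
Reagents that add atoms: 2-methylallylmagnesium chloride, C=C(C)C[Mg]Cl
Why: Brown asymmetric methallylboration proceeds through a closed chair-like six-membered transition state in which the isopinocampheyl groups (from (+)-α-pinene) select one aldehyde face, which should set C2 as S by reagent control.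

Step 4
Reactants: 6 (2Z,4S)-2-iodo-6-methylhepta-2,6-dien-4-ol
Product: 7 (2Z,4S)-2-iodo-6-methylhepta-2,6-dien-4-yl prop-2-enoate
Conditions: CH2=CHCOCl, Et3N, CH2Cl2, −20 → 0 °C
Reagents that add atoms: acryloyl chloride, C=CC(Cl)=O
Why: O-Acylation of the secondary alcohol with an acid chloride and amine base installs the acrylate needed for ring closure.

Step 5
Reactants: 7 (2Z,4S)-2-iodo-6-methylhepta-2,6-dien-4-yl prop-2-enoate
Product: 8 (6S)-6-[(1Z)-2-iodoprop-1-en-1-yl]-4-methyl-5,6-dihydro-2H-pyran-2-one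
Conditions: second-generation Grubbs catalyst RuCl2(=CHPh)(H2IMes)(PCy3) (5 mol %), CH2Cl2 (5 mM), 40 °C
Reagents that add atoms: none
Why: Ring-closing metathesis of the acrylate with the 1,1-disubstituted alkene gives the six-membered unsaturated lactone, whose ring forces C3 and C6 cis on the new C4=C5 bond; the trisubstituted alkenyl iodide is too hindered to enter the metathesis cycle.

Step 6
Reactants: 8 (6S)-6-[(1Z)-2-iodoprop-1-en-1-yl]-4-methyl-5,6-dihydro-2H-pyran-2-one
Product: 9 (2Z,5S,6Z)-7-iodo-3-methylocta-2,6-diene-1,5-diol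
Conditions: i-Bu2AlH, CH2Cl2, −78 → −20 °C
Reagents that add atoms: none
Why: 1,2-Reduction of the unsaturated lactone with i-Bu2AlH releases the Z-trisubstituted allylic alcohol with the geometry that was fixed in the ring.

Step 7
Reactants: 9 (2Z,5S,6Z)-7-iodo-3-methylocta-2,6-diene-1,5-diol
Product: 10 (2Z,5S,6Z)-1,5-bis(tert-butyldimethylsilyloxy)-7-iodo-3-methylocta-2,6-diene (fragment A)
Conditions: TBSCl, imidazole, DMF, rt
Reagents that add atoms: tert-butyldimethylsilyl chloride, CC(C)(C)[Si](C)(C)Cl
Why: Imidazole-mediated silylation protects both hydroxyls as ethers that tolerate t-BuLi and can later be told apart as primary against secondary.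

**Phosphonate and fragment B (steps 8–16)**

Step 8
Reactants: 11 triethyl phosphonoacetate
Product: 12 ethyl 2-(diethoxyphosphoryl)-3-hydroxypropanoate (racemic)
Conditions: (CH2O)n (1 equiv), piperidine (cat.), EtOH, 60 °C
Reagents that add atoms: paraformaldehyde (formaldehyde), C=O
Why: Amine-catalysed aldol-type hydroxymethylation of the doubly activated methylene with one equivalent of formaldehyde should stop at the mono-adduct, the usual precursor of the corresponding vinylphosphonate.

Step 9
Reactants: 12 ethyl 2-(diethoxyphosphoryl)-3-hydroxypropanoate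
Product: 13 ethyl 3-(tert-butyldiphenylsilyloxy)-2-(diethoxyphosphoryl)propanoate (racemic)
Conditions: TBDPSCl, imidazole, CH2Cl2, 0 °C → rt
Reagents that add atoms: tert-butyldiphenylsilyl chloride, CC(C)(C)[Si](Cl)(c1ccccc1)c1ccccc1
Why: Silylation of the primary alcohol gives the bulky, acid-stable TBDPS ether that will sit on C12 and later screen the C12 and C13 protons.

Step 10
Reactants: 14 (R)-solketal; 13 ethyl 3-(tert-butyldiphenylsilyloxy)-2-(diethoxyphosphoryl)propanoate
Product: 16 ethyl (2E)-2-[(tert-butyldiphenylsilyloxy)methyl]-3-[(4R)-2,2-dimethyl-1,3-dioxolan-4-yl]prop-2-enoate, via (S)-glyceraldehyde acetonide 15 (not isolated)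
Conditions: (COCl)2, DMSO, Et3N, CH2Cl2, −78 °C; then 13, LiCl, DBU, MeCN, −20 °C → rt
Reagents that add atoms: none
Why: Swern oxidation followed in the same flask by a Horner–Wadsworth–Emmons olefination under Masamune–Roush conditions avoids isolating and epimerising the aldehyde and should place the ester trans to C8 (E), so that after reduction C13 is trans and C12 cis to C8; C8 is carried unchanged from (R)-solketal.

Step 11
Reactants: 16 ethyl (2E)-2-[(tert-butyldiphenylsilyloxy)methyl]-3-[(4R)-2,2-dimethyl-1,3-dioxolan-4-yl]prop-2-enoate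
Product: 17 (2Z)-2-[(tert-butyldiphenylsilyloxy)methyl]-3-[(4R)-2,2-dimethyl-1,3-dioxolan-4-yl]prop-2-en-1-ol
Conditions: i-Bu2AlH, CH2Cl2, −78 °C
Reagents that add atoms: none
Why: Ester reduction by 1,2-addition of i-Bu2AlH at low temperature gives the allylic alcohol (C13–OH) without touching the silyl ether or the acetonide.

Step 12
Reactants: 17 (2Z)-2-[(tert-butyldiphenylsilyloxy)methyl]-3-[(4R)-2,2-dimethyl-1,3-dioxolan-4-yl]prop-2-en-1-ol
Product: 18 tert-butyl{[(2E)-2-(chloromethyl)-3-[(4R)-2,2-dimethyl-1,3-dioxolan-4-yl]prop-2-en-1-yl]oxy}diphenylsilane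
Conditions: N-chlorosuccinimide, Me2S, CH2Cl2, −20 → 0 °C
Reagents that add atoms: N-chlorosuccinimide, O=C1CCC(=O)N1Cl
Why: Corey–Kim chlorination converts the primary allylic alcohol into the chloride by SN2 displacement of an alkoxysulfonium ion without allylic transposition.

Step 13
Reactants: 18 allylic chloride acetonide
Product: 19 (2R,3E)-5-(tert-butyldiphenylsilyloxy)-4-(chloromethyl)pent-3-ene-1,2-diol
Conditions: AcOH/H2O/THF (3:1:1), 40 °C
Reagents that add atoms: none
Why: Acetal hydrolysis in mild aqueous acid removes the terminal acetonide while the TBDPS ether and the primary allylic chloride should persist.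

Step 14
Reactants: 19 (2R,3E)-5-(tert-butyldiphenylsilyloxy)-4-(chloromethyl)pent-3-ene-1,2-diol
Product: 20 p-methoxybenzylidene acetal of 19 (both acetal epimers)
Conditions: 4-MeOC6H4CH(OMe)2, PPTS (cat.), CH2Cl2, rt
Reagents that add atoms: 4-methoxybenzaldehyde dimethyl acetal, COc1ccc(cc1)C(OC)OC
Why: Acid-catalysed transacetalisation of the 1,2-diol gives the five-membered benzylidene-type acetal, and either acetal epimer serves in the next step.

Step 15
Reactants: 20 p-methoxybenzylidene acetal
Product: 21 (2R,3E)-5-(tert-butyldiphenylsilyloxy)-4-(chloromethyl)-2-[(4-methoxybenzyl)oxy]pent-3-en-1-ol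
Conditions: i-Bu2AlH, CH2Cl2, −78 → 0 °C
Reagents that add atoms: none
Why: Regioselective reductive acetal opening, in which i-Bu2AlH coordinates the less hindered primary oxygen and delivers hydride to the oxocarbenium ion, should leave the PMB ether on the secondary O8 and free C9–OH.

Step 16
Reactants: 21 PMB ether alcohol
Product: 22 (2R,3E)-5-(tert-butyldiphenylsilyloxy)-4-(chloromethyl)-2-[(4-methoxybenzyl)oxy]pent-3-enal (fragment B)
Conditions: Dess–Martin periodinane, NaHCO3, CH2Cl2, 0 °C (used at once)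
Reagents that add atoms: none
Why: Dess–Martin oxidation under buffered, non-basic conditions gives the α-alkoxy aldehyde, whose C8–H lies in the alkene plane (allylic strain with the cis CH2OTBDPS group) and is therefore not activated toward epimerisation.

**Union, ring closure and ring contraction (steps 17–22)**

Step 17
Reactants: 10 fragment A iodide; 22 fragment B aldehyde
Product: 25 open-chain C6–C13 adduct (9R-hydroxy; 8R-OPMB; 2S; C2 and C6 OTBS; C12 OTBDPS; C13 chloride), via alkenyllithium 23 (not isolated), via alkenylmagnesium bromide 24 (not isolated)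
Conditions: 10, t-BuLi (2 equiv), Et2O, −78 °C; MgBr2·OEt2, −78 °C; then 22 premixed with MgBr2·OEt2 in CH2Cl2, −78 °C
Reagents that add atoms: none
Why: Iodine–lithium exchange with retention, transmetalation to magnesium and chelation-controlled addition (Cram chelate of the aldehyde oxygen and the PMB ether on magnesium) should deliver the alkenyl group anti to the C7 substituent, setting C9 as R, syn to C8–O, while the allylic chloride is inert at −78 °C.

Step 18
Reactants: 25 open-chain adduct
Product: 26 8,9-diol (PMB removed)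
Conditions: DDQ, CH2Cl2/pH 7 buffer (10:1), 0 °C
Reagents that add atoms: none
Why: Oxidative PMB cleavage with DDQ in buffered wet solvent frees the C8 hydroxyl without affecting the silyl ethers, the alkenes or the chloride.

Step 19
Reactants: 26 8,9-diol
Product: 27 8,9-O-isopropylidene derivative (trans-dioxolane)
Conditions: Me2C(OMe)2, PPTS (cat.), CH2Cl2, rt
Reagents that add atoms: 2,2-dimethoxypropane, COC(C)(C)OC
Why: Acid-catalysed ketalisation of the syn (threo) diol gives the trans-4,5-disubstituted dioxolane, a base-stable group without acidic C–H bonds that also fixes the conformation at C8.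

Step 20
Reactants: 27 acetonide
Product: 28 C6 alcohol with C13 chloride (seco-ether)
Conditions: HF·pyridine, pyridine, THF, 0 °C
Reagents that add atoms: none
Why: Selective desilylation: buffered HF·pyridine removes the unhindered primary allylic TBS ether much faster than the secondary TBS and the TBDPS ethers and leaves the acetonide intact.

Step 21
Reactants: 28 seco-ether
Product: 29 13-membered cyclic diallylic ether (C6–O–C13; 8,9-acetonide; C2 OTBS; C12 OTBDPS; C8 trans to C13 on C7=C11)
Conditions: NaH, Bu4NI (cat.), THF (1 mM, slow addition), 0 → 40 °C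
Reagents that add atoms: none
Why: Intramolecular Williamson etherification under high dilution, in which the C6 alkoxide displaces the primary allylic chloride at C13 (via the iodide) in a 13-exo-tet SN2 closure, leaves the C7=C11 geometry and all stereocentres untouched.

Step 22
Reactants: 29 13-membered cyclic diallylic ether
Product: 31 (2S,6R,7S,8R,9R)-Z,Z-cyclodecadienol with free C6–OH and the C11(=C13H2)CH2OTBDPS branch on C7, via C6-lithiated ether 30 (not isolated)
Conditions: n-BuLi, THF, −78 → −25 °C; then H2O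
Reagents that add atoms: none
Why: n-BuLi removes a C6 proton (allylic and α to the ring oxygen) and the α-oxyallyllithium 30 undergoes a [2,3]-Wittig shift through a five-membered envelope (C6–O–C13–C11=C7) in which C6–C7 forms as O–C13 breaks, C11=C13 appears and the oxygen ends as the C6 alkoxide. The closest known reaction is the [2,3]-Wittig ring contraction of 13-membered diallylic ethers to germacradienols. The ten-membered carbocycle closes by ring contraction (13 to 10) across the macrocycle, a concerted suprafacial sigmatropic closure and not an exo or endo ionic cyclisation. C7 is controlled by C8: the CH2OTBDPS group cis to C8 holds C8–H in the alkene plane (allylic strain), the dioxolane C8–O bond stands perpendicular, and C6, tethered through C9, should reach C7 on the face anti to that C–O bond, which gives 7S. C6 is controlled by the C7=C11 geometry: with C8 trans to C13 the envelope keeps the C5 vinyl group away from C8, which gives C6–O and C8 anti along C5–C6–C7–C11 (6R). The step needs lithiation at C6 and not at C13 or C12: the C6 protons adjoin the unhindered C5–H carbon, whereas the C13 and C12 protons flank the fully substituted C11 and are screened by the TBDPS group, and a C13 anion would have to bond to the fully substituted C4.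

**Endgame (steps 23–26)**

Step 23
Reactants: 31 cyclodecadienol; 32 (R)-2-methylbutanoic acid
Product: 33 C6 (R)-2-methylbutanoate of 31
Conditions: DCC, DMAP (cat.), CH2Cl2, 0 °C → rt
Reagents that add atoms: none
Why: Steglich esterification acylates the only free hydroxyl, at C6, with the acid whose stereocentre is carried over unchanged.

Step 24
Reactants: 33 ester
Product: 34 C2,C12-diol (8,9-acetonide retained)
Conditions: Bu4NF, AcOH, THF, rt
Reagents that add atoms: none
Why: Fluoride desilylation cleaves both silyl ethers, and buffering with acetic acid keeps the medium near neutral so that the C6 ester should neither migrate nor hydrolyse.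

Step 25
Reactants: 34 diol acetonide
Product: 35 C2,C8,C9,C12-tetraol
Conditions: AcOH/H2O (4:1), 40 °C
Reagents that add atoms: none
Why: Acetal hydrolysis in aqueous acetic acid opens the dioxolane to the 8,9-diol under conditions mild enough for the allylic ester and the Z,Z-diene.

Step 26
Reactants: 35 tetraol
Product: 37 target compound (CNP0176600.1), via lactol 36 (not isolated)
Conditions: TEMPO (cat.), PhI(OAc)2, CH2Cl2, rt
Reagents that add atoms: none
Why: TEMPO/PhI(OAc)2 oxidative lactonisation: the oxoammonium salt oxidises only the primary C12 hydroxyl, the enal is captured by C8–OH as the fused five-membered lactol (closure onto O9 would give a bridged six-membered ring) and the lactol is oxidised to the α-methylene lactone, while the secondary hydroxyls at C2 and C9 should react far more slowly.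

**Compound list**

1 | but-2-yn-1-ol | CC#CCO | starting material
2 | sodium cyclic alkenylaluminate from 1 (five-membered O–Al–C3=C2–C1 ring, two 2-methoxyethoxy ligands) | CC1=CCO[Al-]1(OCCOC)OCCOC.[Na+] | intermediate
3 | (2Z)-3-iodobut-2-en-1-ol | C/C(I)=C/CO | intermediate
4 | (2Z)-3-iodobut-2-enal | C/C(I)=C/C=O | intermediate
5 | diisopinocampheylborinate ester of 6 | C=C(C)C[C@H](OB([C@@H]1C[C@@H]2C[C@H]([C@H]1C)C2(C)C)[C@@H]1C[C@@H]2C[C@H]([C@H]1C)C2(C)C)/C=C(/C)I | intermediate
6 | (2Z,4S)-2-iodo-6-methylhepta-2,6-dien-4-ol | C=C(C)C[C@H](O)/C=C(/C)I | intermediate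
7 | (2Z,4S)-2-iodo-6-methylhepta-2,6-dien-4-yl prop-2-enoate | C=CC(=O)O[C@@H](CC(C)=C)/C=C(/C)I | intermediate
8 | (6S)-6-[(1Z)-2-iodoprop-1-en-1-yl]-4-methyl-5,6-dihydro-2H-pyran-2-one | CC1=CC(=O)O[C@@H](C1)/C=C(/C)I | intermediate
9 | (2Z,5S,6Z)-7-iodo-3-methylocta-2,6-diene-1,5-diol | OC/C=C(/C)C[C@H](O)/C=C(/C)I | intermediate
10 | (2Z,5S,6Z)-1,5-bis(tert-butyldimethylsilyloxy)-7-iodo-3-methylocta-2,6-diene (fragment A; C6 to C1 with C10, C14, C15) | CC(C)(C)[Si](C)(C)OC/C=C(/C)C[C@H](O[Si](C)(C)C(C)(C)C)/C=C(/C)I | intermediate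
11 | triethyl phosphonoacetate | CCOC(=O)CP(=O)(OCC)OCC | starting material
12 | ethyl 2-(diethoxyphosphoryl)-3-hydroxypropanoate (racemic) | CCOC(=O)C(CO)P(=O)(OCC)OCC | intermediate
13 | ethyl 3-(tert-butyldiphenylsilyloxy)-2-(diethoxyphosphoryl)propanoate (racemic) | CCOC(=O)C(CO[Si](c1ccccc1)(c1ccccc1)C(C)(C)C)P(=O)(OCC)OCC | intermediate
14 | (R)-solketal, [(4R)-2,2-dimethyl-1,3-dioxolan-4-yl]methanol | OC[C@@H]1COC(C)(C)O1 | starting material
15 | (4S)-2,2-dimethyl-1,3-dioxolane-4-carbaldehyde | O=C[C@@H]1COC(C)(C)O1 | intermediate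
16 | ethyl (2E)-2-[(tert-butyldiphenylsilyloxy)methyl]-3-[(4R)-2,2-dimethyl-1,3-dioxolan-4-yl]prop-2-enoate | CC1(C)OC[C@@H](/C=C(\CO[Si](c2ccccc2)(c2ccccc2)C(C)(C)C)C(=O)OCC)O1 | intermediate
17 | (2Z)-2-[(tert-butyldiphenylsilyloxy)methyl]-3-[(4R)-2,2-dimethyl-1,3-dioxolan-4-yl]prop-2-en-1-ol | CC1(C)OC[C@@H](/C=C(\CO[Si](c2ccccc2)(c2ccccc2)C(C)(C)C)CO)O1 | intermediate
18 | tert-butyl{[(2E)-2-(chloromethyl)-3-[(4R)-2,2-dimethyl-1,3-dioxolan-4-yl]prop-2-en-1-yl]oxy}diphenylsilane | CC1(C)OC[C@@H](/C=C(\CO[Si](c2ccccc2)(c2ccccc2)C(C)(C)C)CCl)O1 | intermediate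
19 | (2R,3E)-5-(tert-butyldiphenylsilyloxy)-4-(chloromethyl)pent-3-ene-1,2-diol | OC[C@H](O)/C=C(\CO[Si](c1ccccc1)(c1ccccc1)C(C)(C)C)CCl | intermediate
20 | (4R)-4-[(1E)-3-(tert-butyldiphenylsilyloxy)-2-(chloromethyl)prop-1-en-1-yl]-2-(4-methoxyphenyl)-1,3-dioxolane (acetal epimers) | COc1ccc(cc1)C1OC[C@@H](/C=C(\CO[Si](c2ccccc2)(c2ccccc2)C(C)(C)C)CCl)O1 | intermediate
21 | (2R,3E)-5-(tert-butyldiphenylsilyloxy)-4-(chloromethyl)-2-[(4-methoxybenzyl)oxy]pent-3-en-1-ol | OC[C@H](OCc1ccc(OC)cc1)/C=C(\CO[Si](c1ccccc1)(c1ccccc1)C(C)(C)C)CCl | intermediate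
22 | (2R,3E)-5-(tert-butyldiphenylsilyloxy)-4-(chloromethyl)-2-[(4-methoxybenzyl)oxy]pent-3-enal (fragment B; C9, C8, C7, C11, C12, C13) | O=C[C@H](OCc1ccc(OC)cc1)/C=C(\CO[Si](c1ccccc1)(c1ccccc1)C(C)(C)C)CCl | intermediate
23 | alkenyllithium from 10 (Li in place of I, Z retained) | CC(C)(C)[Si](C)(C)OC/C=C(/C)C[C@H](O[Si](C)(C)C(C)(C)C)/C=C(/C)[Li] | intermediate
24 | alkenylmagnesium bromide from 23 | CC(C)(C)[Si](C)(C)OC/C=C(/C)C[C@H](O[Si](C)(C)C(C)(C)C)/C=C(/C)[Mg]Br | intermediate
25 | open-chain adduct C6–C5=C4–C3–C2–C1=C10–C9–C8–C7=C11(C12)(C13): (2S,8R,9R), 1(10)Z, 4Z, C8 cis to C12; C2 and C6 OTBS, C9 OH, C8 OPMB, C12 OTBDPS, C13 Cl | CC(C)(C)[Si](C)(C)OC/C=C(/C)C[C@H](O[Si](C)(C)C(C)(C)C)/C=C(/C)[C@@H](O)[C@H](OCc1ccc(OC)cc1)/C=C(\CO[Si](c1ccccc1)(c1ccccc1)C(C)(C)C)CCl | intermediate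
26 | (8R,9R)-8,9-diol of 25 (PMB removed) | CC(C)(C)[Si](C)(C)OC/C=C(/C)C[C@H](O[Si](C)(C)C(C)(C)C)/C=C(/C)[C@@H](O)[C@H](O)/C=C(\CO[Si](c1ccccc1)(c1ccccc1)C(C)(C)C)CCl | intermediate
27 | 8,9-O-isopropylidene derivative of 26 (trans-dioxolane) | CC(C)(C)[Si](C)(C)OC/C=C(/C)C[C@H](O[Si](C)(C)C(C)(C)C)/C=C(/C)[C@H]1OC(C)(C)O[C@@H]1/C=C(\CO[Si](c2ccccc2)(c2ccccc2)C(C)(C)C)CCl | intermediate
28 | seco-ether: 27 with free C6–OH (C13 chloride, C2 OTBS, C12 OTBDPS, 8,9-acetonide) | OC/C=C(/C)C[C@H](O[Si](C)(C)C(C)(C)C)/C=C(/C)[C@H]1OC(C)(C)O[C@@H]1/C=C(\CO[Si](c2ccccc2)(c2ccccc2)C(C)(C)C)CCl | intermediate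
29 | 13-membered cyclic diallylic ether C6–O–C13 (2S,8R,9R; 1(10)Z, 4Z; C8 trans to C13; 8,9-acetonide; C2 OTBS; C12 OTBDPS) | CC1(C)O[C@@H]2/C=C(\CO[Si](c3ccccc3)(c3ccccc3)C(C)(C)C)COC/C=C(/C)C[C@H](O[Si](C)(C)C(C)(C)C)/C=C(/C)[C@H]2O1 | intermediate
30 | C6-lithiated 29 (α-oxyallyllithium; C6 configuration not defined) | CC1(C)O[C@@H]2/C=C(\CO[Si](c3ccccc3)(c3ccccc3)C(C)(C)C)COC([Li])/C=C(/C)C[C@H](O[Si](C)(C)C(C)(C)C)/C=C(/C)[C@H]2O1 | intermediate
31 | (2S,6R,7S,8R,9R)-Z,Z-cyclodeca-1(10),4-dien-6-ol with C7 branch C(=CH2)CH2OTBDPS, 8,9-acetonide, C2 OTBS | CC1(C)O[C@@H]2[C@@H](C(=C)CO[Si](c3ccccc3)(c3ccccc3)C(C)(C)C)[C@H](O)/C=C(/C)C[C@H](O[Si](C)(C)C(C)(C)C)/C=C(/C)[C@H]2O1 | intermediate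
32 | (R)-2-methylbutanoic acid | CC[C@@H](C)C(=O)O | starting material
33 | C6 (R)-2-methylbutanoate of 31 | CC1(C)O[C@@H]2[C@@H](C(=C)CO[Si](c3ccccc3)(c3ccccc3)C(C)(C)C)[C@H](OC(=O)[C@H](C)CC)/C=C(/C)C[C@H](O[Si](C)(C)C(C)(C)C)/C=C(/C)[C@H]2O1 | intermediate
34 | C2,C12-diol of 33 (8,9-acetonide, C6 ester) | CC1(C)O[C@@H]2[C@@H](C(=C)CO)[C@H](OC(=O)[C@H](C)CC)/C=C(/C)C[C@H](O)/C=C(/C)[C@H]2O1 | intermediate
35 | C2,C8,C9,C12-tetraol with C6 ester (ring stereocentres arranged as in 37) | C=C(CO)[C@H]1[C@H](OC(=O)[C@H](C)CC)/C=C(/C)C[C@H](O)/C=C(/C)[C@@H](O)[C@@H]1O | intermediate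
36 | 8,12-lactol of the C12 aldehyde (C12 epimers) | C=C1C(O)O[C@@H]2[C@@H]1[C@H](OC(=O)[C@H](C)CC)/C=C(/C)C[C@H](O)/C=C(/C)[C@H]2O | intermediate
37 | CNP0176600.1, (2S,6R,7S,8R,9R)-2,9-dihydroxy-6-[(2R)-2-methylbutanoyloxy]germacra-1(10)Z,4Z,11(13)-trien-12,8-olide | C=C1C(=O)O[C@@H]2[C@@H]1[C@H](OC(=O)[C@H](C)CC)/C=C(/C)C[C@H](O)/C=C(/C)[C@H]2O | target

**Count and risks**

Total steps: 26. Longest linear sequence: 19 steps (11 → 37 through steps 8–26). Fragment A takes 7 steps, the phosphonate and fragment B together 9.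

Steps most likely to fail:

1. Step 22 (ring contraction). Lithiation may occur at C13 or C12 instead of C6, followed by a 1,2-shift or by β-elimination toward C8, or the shift may pass through the diastereomeric envelope. The fallback sets out from 28. MnO2 in CH2Cl2 oxidises the primary allylic alcohol to the (Z)-enal chloride F1. CrCl2 with LiI in THF under high dilution then turns the allylic chloride into an allylchromium species that adds through its γ-carbon C7 to the C6 aldehyde (intramolecular Nozaki–Hiyama allylation, chair transition state, anti selective). This forms the same C6–C7 bond with C11=C13 and the free C6–OH. The route is rejoined at 31, and step 21 is spared as well.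

2. Step 17 (fragment union). Chelation control may be lost, the alkenyllithium may suffer a 1,4 oxygen-to-carbon silyl shift before transmetalation, or the aldehyde may epimerise at C8. The fallback sets out from 10 and 22. A Nozaki–Hiyama–Kishi coupling (CrCl2, NiCl2 cat., DMSO/THF) joins them without any lithium reagent and should give 25 together with its C9 epimer F2. Dess–Martin oxidation of the mixture gives the C9 enone F3. A reagent-controlled Corey–Bakshi–Shibata reduction ((R)-2-methyl-CBS-oxazaborolidine, BH3·SMe2, alkenyl arm taken as the larger group) then sets C9. The route is rejoined at 25.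

3. Step 26 (oxidative lactonisation). The secondary allylic hydroxyls at C2 and C9 may be over-oxidised, or the lactol may close onto O9. The fallback sets out from 34, while O8 and O9 are still masked. TEMPO/PhI(OAc)2 oxidises C12–OH to the C12 aldehyde F4. A Pinnick oxidation (NaClO2, NaH2PO4, 2-methylbut-2-ene, t-BuOH/H2O) gives the C12 acid F5. Aqueous acetic acid then removes the acetonide, and the γ-hydroxy acid lactonises onto O8 under thermodynamic control. The route is rejoined at 37.

Further compounds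
F1 | step 22 | (Z)-enal chloride: 28 with C6 oxidised to the aldehyde | O=C/C=C(/C)C[C@H](O[Si](C)(C)C(C)(C)C)/C=C(/C)[C@H]1OC(C)(C)O[C@@H]1/C=C(\CO[Si](c2ccccc2)(c2ccccc2)C(C)(C)C)CCl
F2 | step 17 | C9 epimer of 25 (9S) | CC(C)(C)[Si](C)(C)OC/C=C(/C)C[C@H](O[Si](C)(C)C(C)(C)C)/C=C(/C)[C@H](O)[C@H](OCc1ccc(OC)cc1)/C=C(\CO[Si](c1ccccc1)(c1ccccc1)C(C)(C)C)CCl
F3 | step 17 | C9 enone from 25 and F2 | CC(C)(C)[Si](C)(C)OC/C=C(/C)C[C@H](O[Si](C)(C)C(C)(C)C)/C=C(/C)C(=O)[C@H](OCc1ccc(OC)cc1)/C=C(\CO[Si](c1ccccc1)(c1ccccc1)C(C)(C)C)CCl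
F4 | step 26 | C12 aldehyde of 34 | CC1(C)O[C@@H]2[C@@H](C(=C)C=O)[C@H](OC(=O)[C@H](C)CC)/C=C(/C)C[C@H](O)/C=C(/C)[C@H]2O1
F5 | step 26 | C12 carboxylic acid of 34 | CC1(C)O[C@@H]2[C@@H](C(=C)C(=O)O)[C@H](OC(=O)[C@H](C)CC)/C=C(/C)C[C@H](O)/C=C(/C)[C@H]2O1
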